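**Early times.** At early times the south-east run lost starting material fast: 48% stood at 0.667 h, with target at 10%. By 3.00 h the two together came to 26.0%. From there to 5.00 h the starting material read 5% to 7%, while target rose. So I looked to that late rise for the end amount.

| flask | starting material | second substrate | free enzyme | remark | time |
|---|---|---|---|---|---|
| south-east | 0.10 M | 0.12 M | 10 µM | run made earlier |  |
| east | 0.10 M | 0.24 M | 10 µM | run made earlier |  |
| Thursday's | 0.10 M | 0.120 M (fed, over 25 min) | 10 µM | all else is in the flask from the start; the feed brings no volume worth counting | 5.0 h |
| Wednesday's | 0.10 M | 0.120 M | 10 µM | everything together at the start | 5.0 h |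
| Sunday's | 0.10 M | 0.120 M (fed, over 4.0 h) | 10 µM | all else is in the flask from the start; the feed brings no volume worth counting | 5.0 h |
| Monday's | 0.10 M (fed, over 4.0 h) | 0.120 M | 10 µM | all else is in the flask from the start; the feed brings no volume worth counting | 5.0 h |

south-east run (percent of the starting material charged)

| time / h | target / % | starting material / % |
|---|---|---|
| 0.667 | 10 | 48 |
| 1.33 | 13 | 22 |
| 2.00 | 19 | 11 |
| 3.00 | 21 | 5 |
| 4.00 | 22 | 5 |
| 5.00 | 32 | 7 |

east run (percent of the starting material charged)

| time / min | target / % | starting material / % |
|---|---|---|
| 8.00 | 0 | 81 |
| 12.0 | 4 | 76 |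
| 15.0 | 5 | 66 |
| 25.0 | 8 | 55 |
| 40.0 | 7 | 40 |
| 60.0 | 12 | 24 |
| 90.0 | 17 | 13 |

(standard deviation of a reading: 2 percentage points)

- the best flask by amount of target, in percent of the starting material charged; "all alike" if 1.5 percentage points covers them all (Thursday's / Wednesday's / Sunday's / Monday's / all alike)
- amount of target at the end, in percent of the starting material charged, Thursday's
- amount of target at the end, in percent of the starting material charged, Wednesday's
- amount of target at the end, in percent of the starting material charged, Sunday's
- amount of target at the end, in percent of the starting material charged, Monday's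

**What matters.** I took the numbers in turn. The east run, with twice the second substrate, read 17% at 90.0 min, between south-east's 13% at 1.33 h and 19% at 2.00 h, so an error in that charge seemed to matter little. The late starting material readings barely moved, so they mattered little too. The target reading at 4.00 h mattered most: in my reckoning below, it enters both the carried-forward rise and the average, so a shift of 2 percentage points there moves the answer by 1.5 points, against 1 point for the same shift in the last reading.

**Two rounds.** Wednesday's has the south-east charges, so I reckoned that flask. Carrying the rise from 2.00 h to 4.00 h forward gave 23.5%. The last reading stood higher by 8.5 points, well beyond the scatter. Going round once more, I averaged the two: 27.8%. That gave the late gain, the target added per hour after 2.00 h, as a fraction of the charge: 0.0292 h⁻¹.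

**The forecast.** It said all alike: 25% for Thursday's, 25% for Wednesday's, 24% for Sunday's and 24% for Monday's. Its ground was “Feeding should therefore change little”. For Wednesday's my figure stood higher.

**The result.** Monday's gave most, 29.9%, against 27.6% for Wednesday's, 27.0% for Thursday's and 21.4% for Sunday's. The forecast and the flasks part on the spread, 8.5 points against a margin of 1.5 points. At the end, the dormant form, an off-cycle reservoir, stood at 49.5% in Monday's and 66.2% in Sunday's. At the late gain, Monday's lead over Wednesday's is worth 0.796 h, and Sunday's lag behind Wednesday's 2.12 h.

    starting material + free enzyme ⇌ first complex (K = 24.0 L mol⁻¹, k = 882 L mol⁻¹ s⁻¹)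
    first complex ⇌ loaded enzyme + first product (K = 0.0513 M, k = 1.32 s⁻¹)
    second substrate + loaded enzyme ⇌ second complex (K = 5.54 L mol⁻¹, k = 118 L mol⁻¹ s⁻¹)
    second complex → free enzyme + target (k = 1.83 s⁻¹)
    starting material ⇌ dormant form (K = 6.40, k = 2.44 × 10⁻⁴ s⁻¹)
    starting material + second substrate → uncatalysed product (k = 4.18 × 10⁻⁴ L mol⁻¹ s⁻¹)
    starting material → decomposition product (k = 5.43 × 10⁻⁷ s⁻¹)

**A later reading.** For Monday's flask read at 8.0 h, the late gain added to 29.9% gives 38.6%. The computed flask holds 36.7%.

(Readings and results are calculated on assumed constants, and the scatter is random.)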